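**Plan**

- Retrosynthesis: the isobutyryl C–C bond at ring carbon C5 and the O‑protecting groups go first. The benzene ring is then cut at C1–C6 and C2–C3, each bond joining an oxygen-bearing carbon to a CH2‑pyranone-bearing carbon. This gives a 3‑siloxy‑2‑(pyronylmethyl)cyclobutenone (C3–C6) and a (pyronylmethyl)siloxyalkyne (C1–C2).
- Enabling feature: the central benzene ring carries oxygen on C2, C4 and C6 and carbon substituents on C1, C3 and C5 in strict alternation. A ketene carbonyl and two ynol‑ether oxygens write exactly this pattern.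
- The cyclobutenone is itself the [2+2] adduct of ketene with the same siloxyalkyne, so the benzene ring is one ketene plus two copies of one alkyne.
- Forward order: pyranone ring (silyl enol ether + propargylmalonyl dichloride), O‑benzylation, alkyne to siloxyalkyne, four-membered ring, benzene ring, acylation at the lone ring CH, desilylation, debenzylation.
- Stereochemistry: the target has no stereocentre and no configurable double bond, so nothing has to be set.

Key step: step 9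

Remark: the target is achiral, so the single-enantiomer requirement is met trivially. Silyl enol ether 2 is used as a Z/E mixture because its geometry is lost in the pyranone. Ketene is not an article of commerce, so its generation from acetone is counted as a step.

**Route**

Step 1
Reactants: 1 3‑pentanone
Product: 2 3‑(trimethylsilyloxy)pent‑2‑ene (Z/E mixture)
Conditions: TMSOTf, Et3N, Et2O, 0 °C
Reagents that add atoms: trimethylsilyl triflate, C[Si](C)(C)OS(=O)(=O)C(F)(F)F
Why: Soft enolisation and O‑silylation of a simple ketone (silyl enol ether formation) is routine, and the symmetrical ketone can give only one regioisomer.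

Step 2
Reactants: 3 diethyl 2‑(prop‑2‑yn‑1‑yl)malonate
Product: 4 2‑(prop‑2‑yn‑1‑yl)malonic acid
Conditions: KOH, EtOH/H2O, rt; then aq. HCl, 0 °C
Reagents that add atoms: potassium hydroxide, [K+].[OH-]
Why: Ester saponification at room temperature should leave the terminal alkyne untouched, and cold acidification should keep the malonic acid from decarboxylating.

Step 3
Reactants: 4 2‑(prop‑2‑yn‑1‑yl)malonic acid
Product: 5 2‑(prop‑2‑yn‑1‑yl)malonyl dichloride
Conditions: (COCl)2, DMF (cat.), CH2Cl2, 0 °C to rt; used crude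
Reagents that add atoms: oxalyl chloride, O=C(Cl)C(=O)Cl
Why: Acid chloride formation through the Vilsmeier-type chloroiminium species is standard for monosubstituted malonic acids and needs no base that could form a ketene.

Step 4
Reactants: 2 3‑(trimethylsilyloxy)pent‑2‑ene; 5 2‑(prop‑2‑yn‑1‑yl)malonyl dichloride
Product: 6 6‑ethyl‑4‑hydroxy‑5‑methyl‑3‑(prop‑2‑yn‑1‑yl)‑2H‑pyran‑2‑one
Conditions: Et2O, −78 °C to rt
Reagents that add atoms: none
Why: Acylative pyranone annulation of a silyl enol ether with a malonyl dichloride (C‑acylation at the enol carbon, then O‑acylative lactonisation and enolisation) should place the malonyl substituent at C3 and the ketone residues at C5 and C6.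

Step 5
Reactants: 6 6‑ethyl‑4‑hydroxy‑5‑methyl‑3‑(prop‑2‑yn‑1‑yl)‑2H‑pyran‑2‑one
Product: 7 4‑(benzyloxy)‑6‑ethyl‑5‑methyl‑3‑(prop‑2‑yn‑1‑yl)‑2H‑pyran‑2‑one
Conditions: BnOH, PPh3, DIAD, THF, 0 °C to rt
Reagents that add atoms: benzyl alcohol, OCc1ccccc1
Why: Mitsunobu O‑alkylation of the acidic 4‑hydroxy‑2‑pyranone should alkylate O4 and, being neutral, should avoid base-induced cyclisation of the hydroxyl onto the alkyne.

Step 6
Reactants: 7 4‑(benzyloxy)‑6‑ethyl‑5‑methyl‑3‑(prop‑2‑yn‑1‑yl)‑2H‑pyran‑2‑one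
Product: 10 4‑(benzyloxy)‑6‑ethyl‑5‑methyl‑3‑{3‑[(triisopropylsilyl)oxy]prop‑2‑yn‑1‑yl}‑2H‑pyran‑2‑one, via lithium acetylide 8 (not isolated), via lithium ynolate 9 (not isolated)
Conditions: LiHMDS (2.1 equiv), THF, −78 °C; t‑BuOOLi (from t‑BuOOH and LiHMDS), −78 to 0 °C; TIPSCl, −78 °C to rt
Reagents that add atoms: tert‑butyl hydroperoxide, CC(C)(C)OO; triisopropylsilyl chloride, CC(C)[Si](Cl)(C(C)C)C(C)C
Why: Oxidation of a lithium acetylide by lithium tert‑butyl peroxide to the ynolate, followed by O‑silylation with the bulky chlorosilane, is an established route from terminal alkynes to triisopropylsiloxyalkynes; the non-nucleophilic amide base should spare the lactone, whose 6‑ethyl group is only held as its dienolate by the second equivalent and returns on work-up.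

Step 7
Reactants: 11 acetone
Product: 12 ketene
Conditions: ca. 700 °C (hot-filament ketene generator), gas stream led directly into step 8
Reagents that add atoms: none
Why: Gas-phase pyrolysis of acetone with loss of methane is the classical laboratory source of ketene, and immediate use avoids dimerisation.

Step 8
Reactants: 10 4‑(benzyloxy)‑6‑ethyl‑5‑methyl‑3‑{3‑[(triisopropylsilyl)oxy]prop‑2‑yn‑1‑yl}‑2H‑pyran‑2‑one; 12 ketene
Product: 13 4‑(benzyloxy)‑6‑ethyl‑5‑methyl‑3‑({4‑oxo‑2‑[(triisopropylsilyl)oxy]cyclobut‑1‑en‑1‑yl}methyl)‑2H‑pyran‑2‑one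
Conditions: ketene (excess, gas stream), CH2Cl2, 0 °C to rt
Reagents that add atoms: none
Why: Thermal [2+2] cycloaddition of ketene with a siloxyalkyne is a known entry to 3‑siloxycyclobutenones, and bonding of the ketene carbonyl carbon to the nucleophilic alkyne carbon remote from oxygen should place the pyronylmethyl group at C2.

Step 9
Reactants: 13 4‑(benzyloxy)‑6‑ethyl‑5‑methyl‑3‑({4‑oxo‑2‑[(triisopropylsilyl)oxy]cyclobut‑1‑en‑1‑yl}methyl)‑2H‑pyran‑2‑one; 10 4‑(benzyloxy)‑6‑ethyl‑5‑methyl‑3‑{3‑[(triisopropylsilyl)oxy]prop‑2‑yn‑1‑yl}‑2H‑pyran‑2‑one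
Product: 18 3,3'‑({4‑hydroxy‑2,6‑bis[(triisopropylsilyl)oxy]‑1,3‑phenylene}bis(methylene))bis[4‑(benzyloxy)‑6‑ethyl‑5‑methyl‑2H‑pyran‑2‑one], via vinylketene 14 (not isolated), via vinylcyclobutenone 15 (not isolated), via dienylketene 16 (not isolated), via cyclohexadienone 17 (not isolated)
Conditions: 10 (1.3 equiv), PhMe, 105 °C, sealed tube
Reagents that add atoms: none
Why: Proposed new method: conrotatory 4π opening of 13 should give the 2‑siloxyvinylketene 14, which adds across siloxyalkyne 10 in a [2+2] with the ketene carbonyl carbon bonding to the CH2‑bearing alkyne carbon, giving 4‑vinylcyclobutenone 15. A second 4π opening then gives dienylketene 16, whose thermal disrotatory 6π electrocyclisation closes the six-membered ring as dienone 17, and tautomerisation gives phenol 18. The closest known reaction type is the Danheiser benzannulation of 3‑alkylcyclobutenones with siloxyalkynes to resorcinol monosilyl ethers; a 3‑siloxycyclobutenone partner, which turns the product into a phloroglucinol, has not been established, and its vinylogous-ester stabilisation is expected only to raise the opening temperature. No stereocentre remains in 18, since the quaternary centre of 15 is lost on ring opening. The required [2+2] regiochemistry is secured by the polarisation of the siloxyalkyne (nucleophilic at the carbon remote from oxygen) against the electrophilic ketene carbon. The fully substituted 4‑alkoxypyranones should be too poor as dienes to undergo Diels–Alder addition at this temperature, and their benzyl ethers remove the hydroxyl groups that would otherwise trap the ketenes.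

Step 10
Reactants: 18 3,3'‑({4‑hydroxy‑2,6‑bis[(triisopropylsilyl)oxy]‑1,3‑phenylene}bis(methylene))bis[4‑(benzyloxy)‑6‑ethyl‑5‑methyl‑2H‑pyran‑2‑one]
Product: 19 3,3'‑({4‑hydroxy‑5‑(2‑methylpropanoyl)‑2,6‑bis[(triisopropylsilyl)oxy]‑1,3‑phenylene}bis(methylene))bis[4‑(benzyloxy)‑6‑ethyl‑5‑methyl‑2H‑pyran‑2‑one]
Conditions: i‑PrCOCl, TiCl4, CH2Cl2, −78 to −20 °C
Reagents that add atoms: isobutyryl chloride, CC(C)C(=O)Cl
Why: Friedel–Crafts acylation at the only unsubstituted ring carbon, which is ortho to the free phenol (the titanium phenoxide delivers the acyl group ortho) and activated by three oxygen donors, should proceed at low temperature where the silyl and benzyl ethers persist.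

Step 11
Reactants: 19 3,3'‑({4‑hydroxy‑5‑(2‑methylpropanoyl)‑2,6‑bis[(triisopropylsilyl)oxy]‑1,3‑phenylene}bis(methylene))bis[4‑(benzyloxy)‑6‑ethyl‑5‑methyl‑2H‑pyran‑2‑one]
Product: 20 3,3'‑{[2,4,6‑trihydroxy‑5‑(2‑methylpropanoyl)‑1,3‑phenylene]bis(methylene)}bis[4‑(benzyloxy)‑6‑ethyl‑5‑methyl‑2H‑pyran‑2‑one]
Conditions: TBAF, AcOH, THF, 0 °C
Reagents that add atoms: none
Why: Fluoride cleavage of the two aryl silyl ethers should be fast, and acetic acid buffering keeps the acylphloroglucinol protonated so that base-induced scrambling of the methylene bridges is avoided.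

Step 12
Reactants: 20 3,3'‑{[2,4,6‑trihydroxy‑5‑(2‑methylpropanoyl)‑1,3‑phenylene]bis(methylene)}bis[4‑(benzyloxy)‑6‑ethyl‑5‑methyl‑2H‑pyran‑2‑one]
Product: 21 3,3'‑{[2,4,6‑trihydroxy‑5‑(2‑methylpropanoyl)‑1,3‑phenylene]bis(methylene)}bis(6‑ethyl‑4‑hydroxy‑5‑methyl‑2H‑pyran‑2‑one)
Conditions: H2 (1 atm), Pd/C, EtOAc, rt
Reagents that add atoms: none
Why: Hydrogenolysis of the two benzyl vinylogous esters should be selective, since the hydrogen-bonded aryl ketone and the tetrasubstituted pyranone double bonds are not reduced under these conditions.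

**Compound list**

1 | 3‑pentanone | CCC(=O)CC | starting material
2 | 3‑(trimethylsilyloxy)pent‑2‑ene (Z/E mixture) | CC=C(CC)O[Si](C)(C)C | intermediate
3 | diethyl 2‑(prop‑2‑yn‑1‑yl)malonate | CCOC(=O)C(CC#C)C(=O)OCC | starting material
4 | 2‑(prop‑2‑yn‑1‑yl)malonic acid | OC(=O)C(CC#C)C(=O)O | intermediate
5 | 2‑(prop‑2‑yn‑1‑yl)malonyl dichloride | O=C(Cl)C(CC#C)C(=O)Cl | intermediate
6 | 6‑ethyl‑4‑hydroxy‑5‑methyl‑3‑(prop‑2‑yn‑1‑yl)‑2H‑pyran‑2‑one | CCc1oc(=O)c(CC#C)c(O)c1C | intermediate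
7 | 4‑(benzyloxy)‑6‑ethyl‑5‑methyl‑3‑(prop‑2‑yn‑1‑yl)‑2H‑pyran‑2‑one | CCc1oc(=O)c(CC#C)c(OCc2ccccc2)c1C | intermediate
8 | lithium acetylide of 7 (not isolated; drawn without the reversibly formed dienolate at the ethyl group) | CCc1oc(=O)c(CC#[C-])c(OCc2ccccc2)c1C.[Li+] | intermediate
9 | lithium 3‑[4‑(benzyloxy)‑6‑ethyl‑5‑methyl‑2‑oxo‑2H‑pyran‑3‑yl]prop‑1‑yn‑1‑olate (not isolated) | CCc1oc(=O)c(CC#C[O-])c(OCc2ccccc2)c1C.[Li+] | intermediate
10 | 4‑(benzyloxy)‑6‑ethyl‑5‑methyl‑3‑{3‑[(triisopropylsilyl)oxy]prop‑2‑yn‑1‑yl}‑2H‑pyran‑2‑one | CCc1oc(=O)c(CC#CO[Si](C(C)C)(C(C)C)C(C)C)c(OCc2ccccc2)c1C | intermediate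
11 | acetone | CC(C)=O | starting material
12 | ketene | C=C=O | intermediate
13 | 4‑(benzyloxy)‑6‑ethyl‑5‑methyl‑3‑({4‑oxo‑2‑[(triisopropylsilyl)oxy]cyclobut‑1‑en‑1‑yl}methyl)‑2H‑pyran‑2‑one | O=C1CC(O[Si](C(C)C)(C(C)C)C(C)C)=C1Cc1c(OCc2ccccc2)c(C)c(CC)oc1=O | intermediate
14 | 2‑(pyronylmethyl)‑3‑(triisopropylsilyloxy)buta‑1,3‑dien‑1‑one, the vinylketene (not isolated) | O=C=C(Cc1c(OCc2ccccc2)c(C)c(CC)oc1=O)C(=C)O[Si](C(C)C)(C(C)C)C(C)C | intermediate
15 | 2,4‑bis(pyronylmethyl)‑3‑(triisopropylsilyloxy)‑4‑[1‑(triisopropylsilyloxy)vinyl]cyclobut‑2‑en‑1‑one (racemic, not isolated) | O=C1C(Cc2c(OCc3ccccc3)c(C)c(CC)oc2=O)=C(O[Si](C(C)C)(C(C)C)C(C)C)C1(Cc1c(OCc2ccccc2)c(C)c(CC)oc1=O)C(=C)O[Si](C(C)C)(C(C)C)C(C)C | intermediate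
16 | 2,4‑bis(pyronylmethyl)‑3,5‑bis(triisopropylsilyloxy)hexa‑1,3,5‑trien‑1‑one, ketenyl and siloxyvinyl groups cis (not isolated) | O=C=C(Cc1c(OCc2ccccc2)c(C)c(CC)oc1=O)/C(O[Si](C(C)C)(C(C)C)C(C)C)=C(/Cc1c(OCc2ccccc2)c(C)c(CC)oc1=O)C(=C)O[Si](C(C)C)(C(C)C)C(C)C | intermediate
17 | 2,4‑bis(pyronylmethyl)‑3,5‑bis(triisopropylsilyloxy)cyclohexa‑2,4‑dien‑1‑one (not isolated) | O=C1CC(O[Si](C(C)C)(C(C)C)C(C)C)=C(Cc2c(OCc3ccccc3)c(C)c(CC)oc2=O)C(O[Si](C(C)C)(C(C)C)C(C)C)=C1Cc1c(OCc2ccccc2)c(C)c(CC)oc1=O | intermediate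
18 | 3,3'‑({4‑hydroxy‑2,6‑bis[(triisopropylsilyl)oxy]‑1,3‑phenylene}bis(methylene))bis[4‑(benzyloxy)‑6‑ethyl‑5‑methyl‑2H‑pyran‑2‑one] | Oc1cc(O[Si](C(C)C)(C(C)C)C(C)C)c(Cc2c(OCc3ccccc3)c(C)c(CC)oc2=O)c(O[Si](C(C)C)(C(C)C)C(C)C)c1Cc1c(OCc2ccccc2)c(C)c(CC)oc1=O | intermediate
19 | 3,3'‑({4‑hydroxy‑5‑(2‑methylpropanoyl)‑2,6‑bis[(triisopropylsilyl)oxy]‑1,3‑phenylene}bis(methylene))bis[4‑(benzyloxy)‑6‑ethyl‑5‑methyl‑2H‑pyran‑2‑one] | CC(C)C(=O)c1c(O)c(Cc2c(OCc3ccccc3)c(C)c(CC)oc2=O)c(O[Si](C(C)C)(C(C)C)C(C)C)c(Cc2c(OCc3ccccc3)c(C)c(CC)oc2=O)c1O[Si](C(C)C)(C(C)C)C(C)C | intermediate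
20 | 3,3'‑{[2,4,6‑trihydroxy‑5‑(2‑methylpropanoyl)‑1,3‑phenylene]bis(methylene)}bis[4‑(benzyloxy)‑6‑ethyl‑5‑methyl‑2H‑pyran‑2‑one] | CC(C)C(=O)c1c(O)c(Cc2c(OCc3ccccc3)c(C)c(CC)oc2=O)c(O)c(Cc2c(OCc3ccccc3)c(C)c(CC)oc2=O)c1O | intermediate
21 | 3,3'‑{[2,4,6‑trihydroxy‑5‑(2‑methylpropanoyl)‑1,3‑phenylene]bis(methylene)}bis(6‑ethyl‑4‑hydroxy‑5‑methyl‑2H‑pyran‑2‑one), achiral | CCc1oc(=O)c(Cc2c(O)c(Cc3c(O)c(C)c(CC)oc3=O)c(O)c(C(=O)C(C)C)c2O)c(O)c1C | target

**Step count and risks**

Total step count: 12 (including the generation of ketene).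
Longest linear sequence: 10 steps (3 → 4 → 5 → 6 → 7 → 10 → 13 → 18 → 19 → 20 → 21, i.e. steps 2–6 and 8–12).

Steps most likely to fail:

1. Step 9 (proposed new method). The vinylogous silyl ester character of the cyclobutenone may make its electrocyclic opening too slow below the temperature at which the siloxyalkyne and the pyranones begin to react otherwise. The congested [2+2] at the disubstituted ketene terminus may also lose out to ketene dimerisation or to capture of the ketene by the phenol being formed. The fallback gives up the pericyclic ring construction and uses methylene bridging of a preformed acylphloroglucinol, all of it known chemistry. It sets out from silyl enol ether 2, whose annulation with malonyl dichloride (Et2O, −78 °C to rt) should give 6‑ethyl‑4‑hydroxy‑5‑methyl‑2H‑pyran‑2‑one F1. A Mannich reaction with Eschenmoser's salt (CH2Cl2, rt) should give 3‑[(dimethylamino)methyl]‑6‑ethyl‑4‑hydroxy‑5‑methyl‑2H‑pyran‑2‑one hydroiodide F2. Warming two equivalents of F2 with commercial 2‑methyl‑1‑(2,4,6‑trihydroxyphenyl)propan‑1‑one should release the pyranone methide by loss of dimethylamine and alkylate both free ring carbons of the acylphloroglucinol, so that the route is rejoined directly at target 21.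

2. Step 6. The peroxide anion or the amide base may attack the lactone, the dienolate at the 6‑ethyl group may be oxidised or silylated in competition with the ynolate, and the propargylic position may isomerise towards the allene. The fallback reaches the ynolate by sulfonate cleavage and not by acetylide oxidation. It sets out from alkyne 7, which with Koser's reagent, PhI(OH)OTs, in CHCl3 should give {3‑[4‑(benzyloxy)‑6‑ethyl‑5‑methyl‑2‑oxo‑2H‑pyran‑3‑yl]prop‑1‑yn‑1‑yl}(phenyl)iodonium tosylate F3. Copper(I) triflate catalysis in MeCN should convert this into 3‑[4‑(benzyloxy)‑6‑ethyl‑5‑methyl‑2‑oxo‑2H‑pyran‑3‑yl]prop‑1‑yn‑1‑yl 4‑methylbenzenesulfonate F4. One equivalent of MeLi at −78 °C should attack sulfur to give ynolate 9, and TIPSCl then gives siloxyalkyne 10, where the route is rejoined.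

3. Step 10. The Lewis acid may strip silyl or benzyl ethers, ipso attack at an arm-bearing carbon may expel a pyronylmethyl group, and the bulky silyl ether next to the reacting carbon may make acylation sluggish. The fallback removes the silyl groups first and acylates the free phloroglucinol under Hoesch conditions. It sets out from phenol 18, which with TBAF/AcOH in THF should give 3,3'‑[(2,4,6‑trihydroxy‑1,3‑phenylene)bis(methylene)]bis[4‑(benzyloxy)‑6‑ethyl‑5‑methyl‑2H‑pyran‑2‑one] F5. Isobutyronitrile, ZnCl2 and HCl gas in Et2O at 0 °C should then give the ketiminium chloride 1‑{2,4,6‑trihydroxy‑3,5‑bis[(4‑benzyloxy‑6‑ethyl‑5‑methyl‑2‑oxo‑2H‑pyran‑3‑yl)methyl]phenyl}‑2‑methylpropan‑1‑iminium chloride F6. Hydrolysis in warm water gives ketone 20, where the route is rejoined.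

**Further compounds**

F1 | step 9 | 6‑ethyl‑4‑hydroxy‑5‑methyl‑2H‑pyran‑2‑one | CCc1oc(=O)cc(O)c1C
F2 | step 9 | 3‑[(dimethylamino)methyl]‑6‑ethyl‑4‑hydroxy‑5‑methyl‑2H‑pyran‑2‑one hydroiodide | CCc1oc(=O)c(C[NH+](C)C)c(O)c1C.[I-]
F3 | step 6 | {3‑[4‑(benzyloxy)‑6‑ethyl‑5‑methyl‑2‑oxo‑2H‑pyran‑3‑yl]prop‑1‑yn‑1‑yl}(phenyl)iodonium tosylate | CCc1oc(=O)c(CC#C[I+]c2ccccc2)c(OCc2ccccc2)c1C.Cc1ccc(S(=O)(=O)[O-])cc1
F4 | step 6 | 3‑[4‑(benzyloxy)‑6‑ethyl‑5‑methyl‑2‑oxo‑2H‑pyran‑3‑yl]prop‑1‑yn‑1‑yl 4‑methylbenzenesulfonate | CCc1oc(=O)c(CC#COS(=O)(=O)c2ccc(C)cc2)c(OCc2ccccc2)c1C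
F5 | step 10 | 3,3'‑[(2,4,6‑trihydroxy‑1,3‑phenylene)bis(methylene)]bis[4‑(benzyloxy)‑6‑ethyl‑5‑methyl‑2H‑pyran‑2‑one] | Oc1cc(O)c(Cc2c(OCc3ccccc3)c(C)c(CC)oc2=O)c(O)c1Cc1c(OCc2ccccc2)c(C)c(CC)oc1=O
F6 | step 10 | 1‑{2,4,6‑trihydroxy‑3,5‑bis[(4‑benzyloxy‑6‑ethyl‑5‑methyl‑2‑oxo‑2H‑pyran‑3‑yl)methyl]phenyl}‑2‑methylpropan‑1‑iminium chloride | CC(C)C(=[NH2+])c1c(O)c(Cc2c(OCc3ccccc3)c(C)c(CC)oc2=O)c(O)c(Cc2c(OCc3ccccc3)c(C)c(CC)oc2=O)c1O.[Cl-]
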